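**Retrosynthetic overview**
1. The 2,3-dihydrobenzofuran is the only ring made and it is closed last: acid unmasks the phenols, the p-hydroxybenzylic alcohol gives a p-quinone methide, and the ring-B phenol adds to it (5-exo intramolecular oxa-Michael, 1,6-addition), setting C2 trans to C3.
2. The open-chain precursor 25 comes from an sp2–sp3 Suzuki–Molander coupling of aryl bromide diol 18 with alkyltrifluoroborate 23, which carries the ferulate and the C3 linker.
3. Diol 18 comes from an Evans syn-aldol of arylacetyl imide 12 with MOM-vanillin 14, then LiBH4; this sets the future C3.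
4. Imide 12 comes from 4-bromoguaiacol (O-allylation, Claisen, MOM, oxidative cleavage, N-acylation); borate 23 comes from ferulic acid (allyl ester, MOM, hydroboration, KHF2).

Assumption: the target SMILES is read as the (2R,3S)-trans-dihydrobenzofuran; MOMCl, Bu2BOTf, pinacolborane, RuPhos and (R)-4-benzyl-2-oxazolidinone are taken as purchasable.

**Route**

Step 1
Reactants: 1 4-bromo-2-methoxyphenol; 2 allyl bromide
Product: 3 1-(allyloxy)-4-bromo-2-methoxybenzene
Conditions: K2CO3, acetone, reflux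
Reagents that add atoms: none
Why: Williamson ether synthesis, SN2 O-allylation of the phenoxide.

Step 2
Reactants: 3 1-(allyloxy)-4-bromo-2-methoxybenzene
Product: 5 2-allyl-4-bromo-6-methoxyphenol, via Claisen dienone 4 (not isolated)
Conditions: neat (or PhNEt2), 200 °C, N2
Reagents that add atoms: none
Why: aromatic Claisen [3,3] rearrangement to the only free ortho position, then tautomerisation to the phenol.

Step 3
Reactants: 5 2-allyl-4-bromo-6-methoxyphenol
Product: 6 1-allyl-5-bromo-3-methoxy-2-(methoxymethoxy)benzene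
Conditions: MOMCl, iPr2NEt, CH2Cl2, 0 → 40 °C
Reagents that add atoms: chloromethyl methyl ether (MOMCl), COCCl
Why: O-alkylation of the phenol to a MOM acetal, which survives oxidants, boron enolates, hydride and Pd and is removed by acid in the last step.

Step 4
Reactants: 6 1-allyl-5-bromo-3-methoxy-2-(methoxymethoxy)benzene
Product: 9 2-[5-bromo-3-methoxy-2-(methoxymethoxy)phenyl]acetic acid, via diol 7 (not isolated), via aldehyde 8 (not isolated)
Conditions: KMnO4 (10 mol %), NaIO4 (5 equiv), K2CO3 buffer (pH 8), t-BuOH/H2O, rt; citric acid work-up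
Reagents that add atoms: sodium periodate, [Na+].[O-]I(=O)(=O)=O; potassium permanganate (catalytic oxygen carrier), [K+].[O-][Mn](=O)(=O)=O; water, O
Why: Lemieux–von Rudloff oxidation, in which catalytic permanganate dihydroxylates the terminal alkene, periodate cleaves the diol and the aldehyde is oxidised on to the acid under near-neutral conditions that leave the MOM acetal and aryl bromide alone.

Step 5
Reactants: 9 2-[5-bromo-3-methoxy-2-(methoxymethoxy)phenyl]acetic acid; 10 (R)-4-benzyl-1,3-oxazolidin-2-one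
Product: 12 (R)-4-benzyl-3-{2-[5-bromo-3-methoxy-2-(methoxymethoxy)phenyl]acetyl}-1,3-oxazolidin-2-one, via mixed pivalic anhydride 11 (not isolated)
Conditions: PivCl, Et3N, THF, −20 °C; then 10, LiCl, −20 °C → rt
Reagents that add atoms: none
Why: LiCl-assisted N-acylation of the oxazolidinone through the mixed anhydride, attacked at the less hindered arylacetyl carbonyl.

Step 6
Reactants: 13 vanillin
Product: 14 3-methoxy-4-(methoxymethoxy)benzaldehyde
Conditions: MOMCl, iPr2NEt, CH2Cl2, 0 °C → rt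
Reagents that add atoms: chloromethyl methyl ether (MOMCl), COCCl
Why: MOM protection of the phenol, so that the aldehyde can be used with a boron enolate.

Step 7
Reactants: 12 (R)-4-benzyl-3-{2-[5-bromo-3-methoxy-2-(methoxymethoxy)phenyl]acetyl}-1,3-oxazolidin-2-one; 14 3-methoxy-4-(methoxymethoxy)benzaldehyde
Product: 17 (R)-4-benzyl-3-{(2R,3R)-2-[5-bromo-3-methoxy-2-(methoxymethoxy)phenyl]-3-hydroxy-3-[3-methoxy-4-(methoxymethoxy)phenyl]propanoyl}-1,3-oxazolidin-2-one, via Z-boron enolate 15 (not isolated), via boron aldolate 16 (not isolated)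
Conditions: Bu2BOTf, iPr2NEt, CH2Cl2, −78 → 0 °C; 14, −78 → 0 °C; pH 7 buffer, MeOH, 30% H2O2, 0 °C
Reagents that add atoms: none
Why: Evans syn-aldol, in which the Z-dibutylboron enolate reacts through a Zimmerman–Traxler chair with the benzyl group of the (R)-auxiliary blocking one face, giving the 2R,3R syn adduct; C2 is the future C3 of the target and the carbinol centre is erased later.

Step 8
Reactants: 17 the syn-aldol adduct
Product: 18 (1R,2S)-2-[5-bromo-3-methoxy-2-(methoxymethoxy)phenyl]-1-[3-methoxy-4-(methoxymethoxy)phenyl]propane-1,3-diol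
Conditions: LiBH4, MeOH (1.1 equiv), THF, 0 °C
Reagents that add atoms: none
Why: reductive cleavage of the N-acyl oxazolidinone to the primary alcohol without touching either stereocentre (C2 changes from R to S only because CH2OH ranks below CH(OH)Ar); the auxiliary is recovered.

Step 9
Reactants: 19 (E)-ferulic acid; 2 allyl bromide
Product: 20 allyl (E)-3-(4-hydroxy-3-methoxyphenyl)prop-2-enoate
Conditions: KHCO3, DMF, 40 °C
Reagents that add atoms: none
Why: chemoselective SN2 alkylation of the carboxylate, since bicarbonate does not deprotonate the phenol.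

Step 10
Reactants: 20 allyl (E)-ferulate
Product: 21 allyl (E)-3-[3-methoxy-4-(methoxymethoxy)phenyl]prop-2-enoate
Conditions: MOMCl, iPr2NEt, CH2Cl2, 0 °C → rt
Reagents that add atoms: chloromethyl methyl ether (MOMCl), COCCl
Why: MOM protection of the phenol, so that all three phenol protecting groups fall off together in the last step.

Step 11
Reactants: 21 allyl (E)-3-[3-methoxy-4-(methoxymethoxy)phenyl]prop-2-enoate
Product: 22 3-(4,4,5,5-tetramethyl-1,3,2-dioxaborolan-2-yl)propyl (E)-3-[3-methoxy-4-(methoxymethoxy)phenyl]prop-2-enoate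
Conditions: HBpin (1.2 equiv), [Ir(cod)Cl]2 (1.5 mol %), dppm (3 mol %), CH2Cl2, rt
Reagents that add atoms: pinacolborane, CC1(C)OBOC1(C)C
Why: Ir-catalysed anti-Markovnikov hydroboration, selective for the terminal alkene over the conjugated 1,2-disubstituted cinnamate alkene and the ester.

Step 12
Reactants: 22 the pinacol boronate
Product: 23 potassium trifluoro{3-[(E)-3-(3-methoxy-4-(methoxymethoxy)phenyl)prop-2-enoyloxy]propyl}borate
Conditions: KHF2 (4.5 M aq., 4 equiv), MeOH, rt; pinacol removed by co-evaporation with aq. MeOH; hot acetone extraction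
Reagents that add atoms: potassium hydrogen difluoride, [K+].[F-].F
Why: ligand exchange at boron gives a crystalline, air-stable primary alkyltrifluoroborate that can be weighed for the coupling.

Step 13
Reactants: 18 the aryl bromide diol; 23 the potassium alkyltrifluoroborate
Product: 25 3-{3-[(1R,2S)-1,3-dihydroxy-1-[3-methoxy-4-(methoxymethoxy)phenyl]propan-2-yl]-5-methoxy-4-(methoxymethoxy)phenyl}propyl (E)-3-[3-methoxy-4-(methoxymethoxy)phenyl]prop-2-enoate, via boronic acid 24 (not isolated)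
Conditions: Pd(OAc)2 (5 mol %), RuPhos (10 mol %), K2CO3 (3 equiv), toluene/H2O 10:1, 85 °C
Reagents that add atoms: none
Why: Suzuki–Miyaura (Molander) sp2–sp3 coupling, with slow release of the boronic acid, oxidative addition at the unhindered aryl bromide and RuPhos-promoted reductive elimination outrunning β-hydride elimination; the ester, MOM acetals and free diol tolerate K2CO3.

Step 14
Reactants: 25 the tris-MOM open-chain diol
Product: 28 3-[(2R,3S)-2-(4-hydroxy-3-methoxyphenyl)-3-(hydroxymethyl)-7-methoxy-2,3-dihydro-1-benzofuran-5-yl]propyl (E)-3-(4-hydroxy-3-methoxyphenyl)prop-2-enoate, via triphenol diol 26 (not isolated), via p-quinone methide 27 (not isolated)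
Conditions: conc. HCl (15 equiv), i-PrOH/THF 1:1, 0.02 M, 40 °C
Reagents that add atoms: none
Why: acid removes the three aryl MOM acetals, the freed p-hydroxybenzylic alcohol dehydrates to the p-quinone methide, and the ring-B phenol closes the dihydrofuran by a 5-exo intramolecular oxa-Michael (1,6-conjugate) addition anti to the CH2OH group on the fixed C3 (S) (reversible under acid, so trans is also the thermodynamic isomer), which sets C2 as R.

**Compound list**
1 | 4-bromo-2-methoxyphenol | COc1cc(Br)ccc1O | starting material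
2 | allyl bromide | C=CCBr | starting material
3 | 1-(allyloxy)-4-bromo-2-methoxybenzene | COc1cc(Br)ccc1OCC=C | intermediate
4 | 6-allyl-4-bromo-2-methoxycyclohexa-2,4-dien-1-one [Claisen dienone, racemic, not isolated] | O=C1C(OC)=CC(Br)=CC1CC=C | intermediate
5 | 2-allyl-4-bromo-6-methoxyphenol | COc1cc(Br)cc(CC=C)c1O | intermediate
6 | 1-allyl-5-bromo-3-methoxy-2-(methoxymethoxy)benzene | COCOc1c(CC=C)cc(Br)cc1OC | intermediate
7 | 3-[5-bromo-3-methoxy-2-(methoxymethoxy)phenyl]propane-1,2-diol [racemic, not isolated] | COCOc1c(CC(O)CO)cc(Br)cc1OC | intermediate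
8 | 2-[5-bromo-3-methoxy-2-(methoxymethoxy)phenyl]acetaldehyde [not isolated] | COCOc1c(CC=O)cc(Br)cc1OC | intermediate
9 | 2-[5-bromo-3-methoxy-2-(methoxymethoxy)phenyl]acetic acid | COCOc1c(CC(=O)O)cc(Br)cc1OC | intermediate
10 | (R)-4-benzyl-1,3-oxazolidin-2-one (chiral auxiliary) | O=C1N[C@H](Cc2ccccc2)CO1 | starting material
11 | 2-[5-bromo-3-methoxy-2-(methoxymethoxy)phenyl]acetic pivalic anhydride [not isolated] | COCOc1c(CC(=O)OC(=O)C(C)(C)C)cc(Br)cc1OC | intermediate
12 | (R)-4-benzyl-3-{2-[5-bromo-3-methoxy-2-(methoxymethoxy)phenyl]acetyl}-1,3-oxazolidin-2-one | COCOc1c(CC(=O)N2[C@H](Cc3ccccc3)COC2=O)cc(Br)cc1OC | intermediate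
13 | vanillin (4-hydroxy-3-methoxybenzaldehyde) | COc1cc(C=O)ccc1O | starting material
14 | 3-methoxy-4-(methoxymethoxy)benzaldehyde | COCOc1ccc(C=O)cc1OC | intermediate
15 | (Z)-dibutylboron enolate of 12: (R)-4-benzyl-3-{(Z)-2-[5-bromo-3-methoxy-2-(methoxymethoxy)phenyl]-1-[(dibutylboranyl)oxy]ethenyl}-1,3-oxazolidin-2-one [not isolated] | CCCCB(CCCC)O/C(=C\c1cc(Br)cc(OC)c1OCOC)N1[C@H](Cc2ccccc2)COC1=O | intermediate
16 | O-dibutylboranyl aldolate of 17 (2R,3R) [not isolated] | O=C(N1[C@H](Cc2ccccc2)COC1=O)[C@H](c1cc(Br)cc(OC)c1OCOC)[C@@H](OB(CCCC)CCCC)c1ccc(OCOC)c(OC)c1 | intermediate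
17 | (R)-4-benzyl-3-{(2R,3R)-2-[5-bromo-3-methoxy-2-(methoxymethoxy)phenyl]-3-hydroxy-3-[3-methoxy-4-(methoxymethoxy)phenyl]propanoyl}-1,3-oxazolidin-2-one | O=C(N1[C@H](Cc2ccccc2)COC1=O)[C@H](c1cc(Br)cc(OC)c1OCOC)[C@@H](O)c1ccc(OCOC)c(OC)c1 | intermediate
18 | (1R,2S)-2-[5-bromo-3-methoxy-2-(methoxymethoxy)phenyl]-1-[3-methoxy-4-(methoxymethoxy)phenyl]propane-1,3-diol | OC[C@H](c1cc(Br)cc(OC)c1OCOC)[C@@H](O)c1ccc(OCOC)c(OC)c1 | intermediate
19 | (E)-ferulic acid | COc1cc(/C=C/C(=O)O)ccc1O | starting material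
20 | allyl (E)-3-(4-hydroxy-3-methoxyphenyl)prop-2-enoate | COc1cc(/C=C/C(=O)OCC=C)ccc1O | intermediate
21 | allyl (E)-3-[3-methoxy-4-(methoxymethoxy)phenyl]prop-2-enoate | COCOc1ccc(/C=C/C(=O)OCC=C)cc1OC | intermediate
22 | 3-(4,4,5,5-tetramethyl-1,3,2-dioxaborolan-2-yl)propyl (E)-3-[3-methoxy-4-(methoxymethoxy)phenyl]prop-2-enoate | COCOc1ccc(/C=C/C(=O)OCCCB2OC(C)(C)C(C)(C)O2)cc1OC | intermediate
23 | potassium trifluoro{3-[(E)-3-(3-methoxy-4-(methoxymethoxy)phenyl)prop-2-enoyloxy]propyl}borate | COCOc1ccc(/C=C/C(=O)OCCC[B-](F)(F)F)cc1OC.[K+] | intermediate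
24 | {3-[(E)-3-(3-methoxy-4-(methoxymethoxy)phenyl)prop-2-enoyloxy]propyl}boronic acid [not isolated] | COCOc1ccc(/C=C/C(=O)OCCCB(O)O)cc1OC | intermediate
25 | 3-{3-[(1R,2S)-1,3-dihydroxy-1-[3-methoxy-4-(methoxymethoxy)phenyl]propan-2-yl]-5-methoxy-4-(methoxymethoxy)phenyl}propyl (E)-3-[3-methoxy-4-(methoxymethoxy)phenyl]prop-2-enoate | OC[C@H](c1cc(CCCOC(=O)/C=C/c2ccc(OCOC)c(OC)c2)cc(OC)c1OCOC)[C@@H](O)c1ccc(OCOC)c(OC)c1 | intermediate
26 | 3-{3-[(1R,2S)-1,3-dihydroxy-1-(4-hydroxy-3-methoxyphenyl)propan-2-yl]-4-hydroxy-5-methoxyphenyl}propyl (E)-3-(4-hydroxy-3-methoxyphenyl)prop-2-enoate [not isolated] | OC[C@H](c1cc(CCCOC(=O)/C=C/c2ccc(O)c(OC)c2)cc(OC)c1O)[C@@H](O)c1ccc(O)c(OC)c1 | intermediate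
27 | 3-{4-hydroxy-3-[(2S)-1-hydroxy-3-(3-methoxy-4-oxocyclohexa-2,5-dien-1-ylidene)propan-2-yl]-5-methoxyphenyl}propyl (E)-3-(4-hydroxy-3-methoxyphenyl)prop-2-enoate [p-quinone methide, exocyclic alkene geometry undefined, not isolated] | OC[C@H](c1cc(CCCOC(=O)/C=C/c2ccc(O)c(OC)c2)cc(OC)c1O)C=C1C=CC(=O)C(OC)=C1 | intermediate
28 | 3-[(2R,3S)-2-(4-hydroxy-3-methoxyphenyl)-3-(hydroxymethyl)-7-methoxy-2,3-dihydro-1-benzofuran-5-yl]propyl (E)-3-(4-hydroxy-3-methoxyphenyl)prop-2-enoate | COc1cc(/C=C/C(=O)OCCCc2cc(OC)c3c(c2)[C@@H](CO)[C@H](c2ccc(O)c(OC)c2)O3)ccc1O | target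

**Totals**
Total step count: 14.
Longest linear sequence: 9 steps (1, 2, 3, 4, 5, 7, 8, 13, 14, from 4-bromo-2-methoxyphenol). The ferulate branch is steps 9–12 and the aldehyde branch is step 6.

**Three steps most likely to fail, with fallbacks**

Step 4 (one-pot permanganate/periodate cleavage; risk of over-oxidation at the activated benzylic CH2 or incomplete oxidation). The fallback sets out from 6 and avoids both permanganate and a free arylacetaldehyde. Ozonolysis of 6 (O3, CH2Cl2/MeOH, −78 °C) with NaBH4 work-up gives 2-[5-bromo-3-methoxy-2-(methoxymethoxy)phenyl]ethan-1-ol F1. This is then oxidised to the acid with catalytic TEMPO/NaOCl and stoichiometric NaClO2 in MeCN/phosphate buffer (pH 6.7, 35 °C). The fallback returns to the route at 9.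

Step 11 (Ir-catalysed hydroboration of an allyl ester; risk of allylic C–O cleavage or alkene isomerisation). The fallback sets out from 21 and drops the isolable boron reagents. 21 is hydroborated with 9-BBN-H (THF, 0 °C → rt) to give 3-(9-borabicyclo[3.3.1]nonan-9-yl)propyl (E)-3-[3-methoxy-4-(methoxymethoxy)phenyl]prop-2-enoate F2. This solution is added directly to bromide 18 with PdCl2(dppf) and aqueous K3PO4 in DMF/THF at 50 °C (B-alkyl Suzuki–Miyaura coupling). The fallback returns to the route at 25 and bypasses 22 and 23.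

Step 14 (three MOM cleavages, quinone methide formation and ring closure in one operation with the ferulate ester present; risk of ester solvolysis or formaldehyde-derived by-products). The fallback sets out from 18 and closes the ring before the ester is introduced. The same acid treatment on 18 (conc. HCl, i-PrOH/THF, 40 °C) gives, by the same quinone methide oxa-Michael closure, [(2R,3S)-5-bromo-2-(4-hydroxy-3-methoxyphenyl)-7-methoxy-2,3-dihydro-1-benzofuran-3-yl]methanol F3. Coupling F3 with 23 under the step 13 conditions (one extra equivalent of K2CO3 for the phenol) gives 3-[(2R,3S)-2-(4-hydroxy-3-methoxyphenyl)-3-(hydroxymethyl)-7-methoxy-2,3-dihydro-1-benzofuran-5-yl]propyl (E)-3-[3-methoxy-4-(methoxymethoxy)phenyl]prop-2-enoate F4. Its single remaining MOM group is removed under non-hydrolytic conditions (ZnBr2, n-PrSH, CH2Cl2, 0 °C). The fallback returns to the route at 28.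

**Further compounds**
F1 | step 4 | 2-[5-bromo-3-methoxy-2-(methoxymethoxy)phenyl]ethan-1-ol | COCOc1c(CCO)cc(Br)cc1OC
F2 | step 11 | 3-(9-borabicyclo[3.3.1]nonan-9-yl)propyl (E)-3-[3-methoxy-4-(methoxymethoxy)phenyl]prop-2-enoate | COCOc1ccc(/C=C/C(=O)OCCCB2C3CCCC2CCC3)cc1OC
F3 | step 14 | [(2R,3S)-5-bromo-2-(4-hydroxy-3-methoxyphenyl)-7-methoxy-2,3-dihydro-1-benzofuran-3-yl]methanol | Brc1cc(OC)c2c(c1)[C@@H](CO)[C@H](c1ccc(O)c(OC)c1)O2
F4 | step 14 | 3-[(2R,3S)-2-(4-hydroxy-3-methoxyphenyl)-3-(hydroxymethyl)-7-methoxy-2,3-dihydro-1-benzofuran-5-yl]propyl (E)-3-[3-methoxy-4-(methoxymethoxy)phenyl]prop-2-enoate | COCOc1ccc(/C=C/C(=O)OCCCc2cc(OC)c3c(c2)[C@@H](CO)[C@H](c2ccc(O)c(OC)c2)O3)cc1OC
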